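The target is read as decarboxycitrinin (quinone methide half) joined through C7–CH2–C7' to its own dihydro form (isochroman half). Everything rests on the O2–C3 bond of the dihydropyran ring of the quinone methide: O2 is the formyl oxygen on C1 of a 2,4-dihydroxybenzaldehyde and C3 carries a mesylate in an erythro (2S,3S) side chain, made in one step from (2S,3S)-2,3-epoxybutane and carried as the dimethyl ether. Unmasking the phenols lets the formyl oxygen displace the mesylate: one operation closes the pyran, inverts C3 to the trans-(3R,4S) pattern and dearomatises the carbocycle. NaBH4 reduction of part of this product gives the isochroman half; a Mannich/ortho-quinone methide union installs the bridge.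

Key step: step 6

Remark: atoms are numbered as in isochromene (C1, O2, C3, C4, C4a, C5 to C8, C8a), the quinone methide half is written in the 8-oxo/6-hydroxy tautomeric form of the target SMILES, and (2S,3S)-2,3-dimethyloxirane is taken as a catalogue compound.

Step 1
Reactants: 1 1-bromo-3,5-dimethoxybenzene
Product: 2 2-bromo-4,6-dimethoxybenzaldehyde
Conditions: POCl3, DMF, 0 → 90 °C; then aq. NaOAc
Reagents that add atoms: N,N-dimethylformamide, CN(C)C=O (formyl carbon); water, O (carbonyl oxygen, on hydrolysis of the iminium salt)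
Why: Vilsmeier–Haack formylation, in which the chloroiminium ion should attack the ring carbon para to one methoxy group and ortho to the other (next to bromine) and not the shielded carbon between the two methoxy groups.

Step 2
Reactants: 2 2-bromo-4,6-dimethoxybenzaldehyde
Product: 3 1-bromo-3,5-dimethoxy-2-methylbenzene
Conditions: Et3SiH (3 equiv), TFA, CH2Cl2, 0 °C → rt
Reagents that add atoms: none
Why: Ionic hydrogenation (Kursanov–Parnes reduction), in which the protonated aldehyde and then the benzylic cation stabilised by the ortho and para methoxy groups each accept hydride from the silane, so that CHO should be taken down to CH3 without loss of the aryl bromide.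

Step 3
Reactants: 3 1-bromo-3,5-dimethoxy-2-methylbenzene, 4 (2S,3S)-2,3-dimethyloxirane
Product: 6 (2S,3S)-3-(3,5-dimethoxy-2-methylphenyl)butan-2-ol, via arylmagnesium bromide 5 (not isolated)
Conditions: Mg, THF, 50 °C; then CuI (10 mol%), 4, −30 → 0 °C; aq. NH4Cl
Reagents that add atoms: magnesium, [Mg] (held only in intermediate 5)
Why: CuI-catalysed Grignard opening of an epoxide by SN2, in which attack at either of the two equivalent carbons of the C2-symmetric epoxide inverts that carbon and leaves the carbinol carbon untouched, so that a single erythro (2S,3S) alcohol should form that already holds C4 (S) of the target and has C3 in the configuration opposite to the final one.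

Step 4
Reactants: 6 (2S,3S)-3-(3,5-dimethoxy-2-methylphenyl)butan-2-ol
Product: 7 (2S,3S)-3-(3,5-dimethoxy-2-methylphenyl)butan-2-yl methanesulfonate
Conditions: MsCl, Et3N, CH2Cl2, 0 °C
Reagents that add atoms: methanesulfonyl chloride, CS(=O)(=O)Cl
Why: O-sulfonylation (mesylation) of a secondary alcohol, which forms only an O–S bond and so should keep the (S) configuration at the carbinol carbon while turning its oxygen into a leaving group.

Step 5
Reactants: 7 (2S,3S)-3-(3,5-dimethoxy-2-methylphenyl)butan-2-yl methanesulfonate
Product: 8 (2S,3S)-3-(2-formyl-3,5-dimethoxy-6-methylphenyl)butan-2-yl methanesulfonate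
Conditions: POCl3, DMF, 0 → 40 °C; then aq. NaOAc, 0 °C
Reagents that add atoms: N,N-dimethylformamide, CN(C)C=O (formyl carbon); water, O (carbonyl oxygen, on hydrolysis of the iminium salt)
Why: Vilsmeier–Haack formylation, which should go to the ring carbon next to the side chain (para to one methoxy group, ortho to the other) because the only other free carbon lies between two methoxy groups, while the β-branched secondary mesylate should resist chloride at this temperature.

Step 6
Reactants: 8 (2S,3S)-3-(2-formyl-3,5-dimethoxy-6-methylphenyl)butan-2-yl methanesulfonate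
Product: 10 (3R,4S)-6-hydroxy-3,4,5-trimethyl-3,4-dihydro-8H-isochromen-8-one (decarboxycitrinin), via dihydroxy aldehyde mesylate 9 (not isolated)
Conditions: BBr3 (5 equiv), CH2Cl2, −78 → 0 °C; cold aq. NaHCO3; then NaHCO3, DMF (0.01 M), 45 °C
Reagents that add atoms: none
Why: Proposed new method: BBr3 should cleave both aryl methyl ethers (Lewis adduct, then bromide attack on methyl) and spare the sulfonate ester, after which bicarbonate deprotonates the 5-hydroxyl para to the formyl group of 9, and the resulting vinylogous carboxylate attacks the mesylate-bearing carbon through its formyl oxygen, so that the carbocycle is dearomatised to the quinone methide as the O2–C3 bond forms. The closest known reaction types are the invertive lactonisation of carboxylate salts onto secondary sulfonates and the O-alkylation of cyclic 1,3-diketone enolates to vinylogous esters, whereas the same displacement through the carbonyl oxygen of a hydroxybenzaldehyde is not established. The dihydropyran ring closes in the 6-exo-tet mode. The new stereocentre C3 is set by SN2 inversion of the (S)-mesylate to (R), and C4 (S) is not involved, so the trans-3,4-dimethyl pattern follows from the erythro precursor. The step needs alkylation at the formyl oxygen in preference to intermolecular phenoxide alkylation and to E2 elimination toward the benzylic hydrogen: both phenolic oxygens are meta to the side chain and cannot reach C3, only the formyl oxygen can close a six-membered ring, and high dilution with a weak base disfavours the competing paths.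

Step 7
Reactants: 10 (3R,4S)-6-hydroxy-3,4,5-trimethyl-3,4-dihydro-8H-isochromen-8-one (about half of the material)
Product: 11 (3R,4S)-3,4,5-trimethyl-3,4-dihydro-1H-isochromene-6,8-diol
Conditions: NaBH4, MeOH, 0 °C; then H2O
Reagents that add atoms: none
Why: Conjugate (1,6) hydride reduction of a quinone methide, in which hydride should add to the exocyclic C1 and rearomatise the carbocycle to the resorcinol, leaving C3 and C4 untouched.

Step 8
Reactants: 11 (3R,4S)-3,4,5-trimethyl-3,4-dihydro-1H-isochromene-6,8-diol, 10 (3R,4S)-6-hydroxy-3,4,5-trimethyl-3,4-dihydro-8H-isochromen-8-one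
Product: 13 (3R,4S)-7-{[(3R,4S)-6,8-dihydroxy-3,4,5-trimethyl-3,4-dihydro-1H-isochromen-7-yl]methyl}-6-hydroxy-3,4,5-trimethyl-3,4-dihydro-8H-isochromen-8-one (the target), via Mannich base hydroiodide 12 (not isolated)
Conditions: Eschenmoser's salt (dimethylmethylideneammonium iodide, 1.0 equiv), MeCN, rt; then 10, NaOAc, 70 °C
Reagents that add atoms: dimethylmethylideneammonium iodide (Eschenmoser's salt), C=[N+](C)C.[I-] (bridging CH2)
Why: Phenol Mannich reaction at the only free ring carbon of 11 (C7, between the two hydroxyls), followed by thermal loss of dimethylamine to an ortho-quinone methide that should be trapped by Michael addition of the nucleophilic C7 of the vinylogous acid 10 (flanked by C6–OH and C8=O), with no stereocentre formed.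

Compound list
1 | 1-bromo-3,5-dimethoxybenzene | COc1cc(Br)cc(OC)c1 | starting material
2 | 2-bromo-4,6-dimethoxybenzaldehyde | O=Cc1c(Br)cc(OC)cc1OC | intermediate
3 | 1-bromo-3,5-dimethoxy-2-methylbenzene | Cc1c(Br)cc(OC)cc1OC | intermediate
4 | (2S,3S)-2,3-dimethyloxirane (trans-2,3-epoxybutane) | C[C@@H]1O[C@H]1C | starting material
5 | (3,5-dimethoxy-2-methylphenyl)magnesium bromide | Cc1c([Mg]Br)cc(OC)cc1OC | intermediate
6 | (2S,3S)-3-(3,5-dimethoxy-2-methylphenyl)butan-2-ol | C[C@H](O)[C@@H](C)c1cc(OC)cc(OC)c1C | intermediate
7 | (2S,3S)-3-(3,5-dimethoxy-2-methylphenyl)butan-2-yl methanesulfonate | C[C@H](OS(C)(=O)=O)[C@@H](C)c1cc(OC)cc(OC)c1C | intermediate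
8 | (2S,3S)-3-(2-formyl-3,5-dimethoxy-6-methylphenyl)butan-2-yl methanesulfonate | C[C@H](OS(C)(=O)=O)[C@@H](C)c1c(C=O)c(OC)cc(OC)c1C | intermediate
9 | (2S,3S)-3-(2-formyl-3,5-dihydroxy-6-methylphenyl)butan-2-yl methanesulfonate | C[C@H](OS(C)(=O)=O)[C@@H](C)c1c(C=O)c(O)cc(O)c1C | intermediate
10 | (3R,4S)-6-hydroxy-3,4,5-trimethyl-3,4-dihydro-8H-isochromen-8-one (decarboxycitrinin) | CC1=C2C(=CO[C@H](C)[C@H]2C)C(=O)C=C1O | intermediate
11 | (3R,4S)-3,4,5-trimethyl-3,4-dihydro-1H-isochromene-6,8-diol | c1c(O)c(C)c2c(c1O)CO[C@H](C)[C@H]2C | intermediate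
12 | (3R,4S)-7-[(dimethylamino)methyl]-3,4,5-trimethyl-3,4-dihydro-1H-isochromene-6,8-diol hydroiodide | C[NH+](C)Cc1c(O)c(C)c2c(c1O)CO[C@H](C)[C@H]2C.[I-] | intermediate
13 | (3R,4S)-7-{[(3R,4S)-6,8-dihydroxy-3,4,5-trimethyl-3,4-dihydro-1H-isochromen-7-yl]methyl}-6-hydroxy-3,4,5-trimethyl-3,4-dihydro-8H-isochromen-8-one | CC1=C2C(=CO[C@H](C)[C@H]2C)C(=O)C(Cc2c(O)c(C)c3c(c2O)CO[C@H](C)[C@H]3C)=C1O | target

Total step count: 8. Longest linear sequence: 8 (steps 1 to 8; step 7 draws on part of 10 and step 8 joins 10 with 11).

Steps most likely to fail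

Step 6 (proposed new method). The mesylate may be exchanged for bromide during the BBr3 stage, which after closure would mean two inversions and the cis-3,4-dimethyl series. E2 elimination toward the benzylic hydrogen may also compete, or the formyl oxygen may prove too weak a nucleophile. The fallback uses known chemistry, sets out from 8 and comes back at 10. Pinnick oxidation of the aldehyde (NaClO2, NaH2PO4, 2-methyl-2-butene, t-BuOH/H2O) would give 2-[(2S,3S)-3-(methanesulfonyloxy)butan-2-yl]-4,6-dimethoxy-3-methylbenzoic acid F1. Cs2CO3 in DMF would then close the δ-lactone by carboxylate SN2 with inversion at the mesylate carbon, giving (3R,4S)-6,8-dimethoxy-3,4,5-trimethyl-3,4-dihydro-1H-isochromen-1-one F2. BBr3 in CH2Cl2 would cleave the methyl ethers to (3R,4S)-6,8-dihydroxy-3,4,5-trimethyl-3,4-dihydro-1H-isochromen-1-one F3. Excess i-Bu2AlH at −78 °C would reduce the lactone to the lactol (3R,4S)-3,4,5-trimethyl-3,4-dihydro-1H-isochromene-1,6,8-triol F4, which should lose water on dilute acid work-up to give 10.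

Step 5. The sulfonate may be lost by chloride substitution or ionisation under the Vilsmeier conditions, or formylation may stray to the carbon between the methoxy groups. The fallback places C1 on the ring before the side chain, sets out from 3 and comes back at 8. Vilsmeier formylation of 3 (para to methoxy, next to bromine) would give 2-bromo-4,6-dimethoxy-3-methylbenzaldehyde F5. Ethane-1,2-diol with TsOH in toluene would protect it as 2-(2-bromo-4,6-dimethoxy-3-methylphenyl)-1,3-dioxolane F6. Mg in THF would give [2-(1,3-dioxolan-2-yl)-3,5-dimethoxy-6-methylphenyl]magnesium bromide F7, and CuI-catalysed opening of 4 would give (2S,3S)-3-[2-(1,3-dioxolan-2-yl)-3,5-dimethoxy-6-methylphenyl]butan-2-ol F8. MsCl and Et3N would give (2S,3S)-3-[2-(1,3-dioxolan-2-yl)-3,5-dimethoxy-6-methylphenyl]butan-2-yl methanesulfonate F9, and acetal hydrolysis (PPTS, acetone/H2O) would release 8.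

Step 8. Homodimerisation may intervene, either by aminomethylation of 10 with unconsumed iminium salt or by addition of 11 to its own ortho-quinone methide, and amine may add reversibly at C1 of the quinone methide. The fallback builds the bridge at the aldehyde oxidation level, sets out from 11 (with 10) and comes back at 13. Vilsmeier formylation of 11 at its only free ring carbon would give (3R,4S)-6,8-dihydroxy-3,4,5-trimethyl-3,4-dihydro-1H-isochromene-7-carbaldehyde F10. Proline-catalysed Knoevenagel condensation of this aldehyde with 10 would give the 7-arylidene-6,8-dione intermediate F11 in the flask. Diethyl 2,6-dimethyl-1,4-dihydropyridine-3,5-dicarboxylate (Hantzsch ester) would reduce it there by conjugate hydride transfer to 13 (organocatalytic reductive alkylation of a cyclic 1,3-dicarbonyl).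

Further compounds
F1 | step 6 | 2-[(2S,3S)-3-(methanesulfonyloxy)butan-2-yl]-4,6-dimethoxy-3-methylbenzoic acid | C[C@H](OS(C)(=O)=O)[C@@H](C)c1c(C(=O)O)c(OC)cc(OC)c1C
F2 | step 6 | (3R,4S)-6,8-dimethoxy-3,4,5-trimethyl-3,4-dihydro-1H-isochromen-1-one | c1c(OC)c(C)c2c(c1OC)C(=O)O[C@H](C)[C@H]2C
F3 | step 6 | (3R,4S)-6,8-dihydroxy-3,4,5-trimethyl-3,4-dihydro-1H-isochromen-1-one | c1c(O)c(C)c2c(c1O)C(=O)O[C@H](C)[C@H]2C
F4 | step 6 | (3R,4S)-3,4,5-trimethyl-3,4-dihydro-1H-isochromene-1,6,8-triol (lactol, either C1 epimer) | c1c(O)c(C)c2c(c1O)C(O)O[C@H](C)[C@H]2C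
F5 | step 5 | 2-bromo-4,6-dimethoxy-3-methylbenzaldehyde | O=Cc1c(Br)c(C)c(OC)cc1OC
F6 | step 5 | 2-(2-bromo-4,6-dimethoxy-3-methylphenyl)-1,3-dioxolane | COc1cc(OC)c(C)c(Br)c1C1OCCO1
F7 | step 5 | [2-(1,3-dioxolan-2-yl)-3,5-dimethoxy-6-methylphenyl]magnesium bromide | COc1cc(OC)c(C)c([Mg]Br)c1C1OCCO1
F8 | step 5 | (2S,3S)-3-[2-(1,3-dioxolan-2-yl)-3,5-dimethoxy-6-methylphenyl]butan-2-ol | C[C@H](O)[C@@H](C)c1c(C2OCCO2)c(OC)cc(OC)c1C
F9 | step 5 | (2S,3S)-3-[2-(1,3-dioxolan-2-yl)-3,5-dimethoxy-6-methylphenyl]butan-2-yl methanesulfonate | C[C@H](OS(C)(=O)=O)[C@@H](C)c1c(C2OCCO2)c(OC)cc(OC)c1C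
F10 | step 8 | (3R,4S)-6,8-dihydroxy-3,4,5-trimethyl-3,4-dihydro-1H-isochromene-7-carbaldehyde | O=Cc1c(O)c(C)c2c(c1O)CO[C@H](C)[C@H]2C
F11 | step 8 | (3R,4S)-7-{[(3R,4S)-6,8-dihydroxy-3,4,5-trimethyl-3,4-dihydro-1H-isochromen-7-yl]methylidene}-3,4,5-trimethyl-3,4-dihydro-6H-isochromene-6,8(7H)-dione | CC1=C2C(=CO[C@H](C)[C@H]2C)C(=O)C(=Cc2c(O)c(C)c3c(c2O)CO[C@H](C)[C@H]3C)C1=O
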